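**Retrosynthetic overview**
- The C6 ester comes from an α'-hydroxy enone and (2R,3R)-epoxyangelic acid (made from angelic acid by reduction, Sharpless epoxidation and oxidation); the C7 alcohol is released last.
- O6 comes from enolate hydroxylation at C6 anti to isopropyl; the enone from a C2 selenoxide elimination; the C1 oxygen from an O7-tethered hydrosilylation and oxidation of the C1=C6 alkene.
- The cis O4/isopropyl pair comes from syn SN2' opening of a 7-oxanorbornene by isopropyllithium at C5: C1–O breaks, the bridge oxygen stays on C4 and is acylated with angelic acid.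
- The 7-oxanorbornene comes from furan and 3-acryloyloxazolidin-2-one by a copper bis(oxazoline)-catalysed endo Diels–Alder reaction. The carbocycle is the only ring closed in the main line (step 1); the oxirane ring is made on the side-chain acid (step 14).
- Feature: on the six-membered carbocycle the oxygens on C1 (ketone) and C4 (angelate) stand 1,4 to each other with C6 and C5 between them, like the two α-carbons and two β-carbons of furan; C2–C3 with the exocyclic C7 is an acrylate unit.

Key step: step 1

**Remarks**
- Numbering: C1 is the ketone carbon, C2 carries C7 (the CH2OH carbon), then C3, C4 (angelate, O4), C5 (isopropyl), C6 (epoxyangelate, O6). TBS is tert-butyldimethylsilyl.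
- L is 2,2'-(propane-2,2-diyl)bis[(4R)-4-tert-butyl-4,5-dihydro-1,3-oxazole], (R,R)-t-Bu-box. It is assumed to give the (1R,2R,4R) adduct, the mirror image of the adduct expected from the (S,S) ligand.
- Isopropyllithium replaces a palladium/dialkylzinc opening because an isopropylpalladium species can lose β-hydride. O6 is introduced on the enone enolate and not by dihydroxylation, so that C1 and C6 never carry two secondary hydroxyls that would have to be told apart.

**Route**

Step 1
Reactants: 1 furan; 2 3-acryloyl-1,3-oxazolidin-2-one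
Product: 3 3-[(1R,2R,4R)-7-oxabicyclo[2.2.1]hept-5-ene-2-carbonyl]-1,3-oxazolidin-2-one (endo adduct)
Conditions: [Cu(L)](SbF6)2 (5 mol %), furan (10 equiv), CH2Cl2, −78 °C; crystallised cold
Reagents that add atoms: none
Why: The imide chelates the cationic divalent copper centre through both carbonyl oxygens in the s-cis form, which lowers its LUMO and shields one enantioface with a tert-butyl group of the ligand, so furan adds to the open face in a concerted suprafacial [4+2] cycloaddition. The closest known reaction type is the bis(oxazoline)copper-catalysed Diels–Alder reaction of acrylimides with cyclic dienes, furan included. The six-membered carbocycle C1–C6 closes intermolecularly by forming C1–C2 and C3–C4 in one event, the furan oxygen becoming the one-atom bridge. C2 is set by the ligand-controlled face of the dienophile, and C1 and C4 follow from the endo approach of the chelated carbonyl under the diene, so the C4–O centre that survives to the target comes from the catalyst. The step needs enantioface and endo selectivity under kinetic control; −78 °C keeps the adduct from reverting and the minor exo adduct should be removed by crystallisation.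

Step 2
Reactants: 3
Product: 4 [(1R,2S,4R)-7-oxabicyclo[2.2.1]hept-5-en-2-yl]methanol
Conditions: LiBH4, MeOH (1 equiv), THF, 0 °C, directly after step 1
Reagents that add atoms: none
Why: Hydride cleavage of the N-acyloxazolidinone reduces the exocyclic carbonyl to the primary alcohol at 0 °C without epimerising C2 and removes the activating group before the adduct can undergo retro-Diels–Alder reaction.

Step 3
Reactants: 4
Product: 5 tert-butyl(dimethyl){[(1R,2S,4R)-7-oxabicyclo[2.2.1]hept-5-en-2-yl]methoxy}silane
Conditions: TBSCl, imidazole, CH2Cl2, 0 °C to rt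
Reagents that add atoms: tert-butyl(chloro)dimethylsilane, CC(C)(C)[Si](C)(C)Cl
Why: Standard silylation of a primary alcohol gives an ether that is inert to the organolithium and makes the endo side chain bulky and poorly coordinating.

Step 4
Reactants: 5; 6 isopropyllithium
Product: 7 (1R,2S,5R)-5-{[tert-butyl(dimethyl)silyl]oxymethyl}-2-(propan-2-yl)cyclohex-3-en-1-ol (OH cis to isopropyl; CH2OTBS trans to both)
Conditions: iPrLi (2 equiv), Et2O/pentane, −78 to 0 °C; then H2O
Reagents that add atoms: none
Why: Syn SN2' ring opening of a 7-oxanorbornene by an alkyllithium: lithium held by the bridge oxygen delivers isopropyl to the exo face of C5, the alkene carbon remote from the endo C2 side chain (attack at C6 would push H6 into that side chain), C1–O breaks and the oxygen stays on C4, so C5 is set by the bicyclic framework with isopropyl cis to O4.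

Step 5
Reactants: 7; 8 angelic acid ((Z)-2-methylbut-2-enoic acid)
Product: 10 (1R,2S,5R)-5-{[tert-butyl(dimethyl)silyl]oxymethyl}-2-(propan-2-yl)cyclohex-3-en-1-yl (Z)-2-methylbut-2-enoate, via mixed anhydride 9 (not isolated)
Conditions: 8, 2,4,6-trichlorobenzoyl chloride, Et3N, toluene, rt; then 7, toluene, 80 °C
Reagents that add atoms: none
Why: Yamaguchi-type esterification through the preformed mixed anhydride without a nucleophilic catalyst is known to acylate hindered secondary alcohols with angelic acid without Z to E isomerisation, and it touches no stereocentre.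

Step 6
Reactants: 10
Product: 11 (1R,2S,5R)-5-(hydroxymethyl)-2-(propan-2-yl)cyclohex-3-en-1-yl (Z)-2-methylbut-2-enoate
Conditions: HF·pyridine, pyridine, THF, 0 °C to rt
Reagents that add atoms: none
Why: Buffered fluoride cleaves the primary silyl ether and leaves the angelate and the alkene untouched, freeing O7 as the anchor for the silicon tether.

Step 7
Reactants: 11
Product: 14 (1R,2R,4S,5S)-4-hydroxy-5-(hydroxymethyl)-2-(propan-2-yl)cyclohexyl (Z)-2-methylbut-2-enoate (C1 hydroxyl cis to C7), via dimethylsilyl ether 12 (not isolated), via oxasilolane 13 (not isolated)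
Conditions: (HMe2Si)2NH, rt, then evaporate; H2PtCl6·6H2O (0.1 mol %), THF, 60 °C; then 30% H2O2, KF, KHCO3, THF/MeOH, rt
Reagents that add atoms: hydrogen peroxide, OO
Why: Tamao intramolecular hydrosilylation and oxidation: the silicon hydride tethered to O7 adds across C1=C6 in the 5-exo sense, so silicon goes only to C1 on the face of the C2 side chain, and the C–Si bond is oxidised with retention to the C1 alcohol (this centre later becomes the ketone), while C6 stays CH2.

Step 8
Reactants: 14
Product: 15 (1R,2R,4S,5S)-5-{[tert-butyl(dimethyl)silyl]oxymethyl}-4-hydroxy-2-(propan-2-yl)cyclohexyl (Z)-2-methylbut-2-enoate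
Conditions: TBSCl (1.05 equiv), imidazole, CH2Cl2, 0 °C
Reagents that add atoms: tert-butyl(chloro)dimethylsilane, CC(C)(C)[Si](C)(C)Cl
Why: The primary hydroxyl is silylated much faster than the hindered secondary C1 hydroxyl, so the diol is differentiated by sterics alone.

Step 9
Reactants: 15
Product: 16 (1R,2R,5S)-5-{[tert-butyl(dimethyl)silyl]oxymethyl}-4-oxo-2-(propan-2-yl)cyclohexyl (Z)-2-methylbut-2-enoate
Conditions: Dess–Martin periodinane, CH2Cl2, 0 °C to rt
Reagents that add atoms: none
Why: Periodinane oxidation of the secondary alcohol gives the C1 ketone under near-neutral conditions that spare the silyl ether, the angelate and the β-silyloxy ketone.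

Step 10
Reactants: 16
Product: 18 C2-phenylselanyl ketone (16 with PhSe on C2, drawn anti to O4; the C2 configuration is of no consequence), via trimethylsilyl enol ether 17 (not isolated)
Conditions: Me3SiOTf, Et3N, CH2Cl2, 0 °C to rt (equilibrating); then PhSeCl, THF, −78 °C
Reagents that add atoms: phenylselenyl chloride, Cl[Se]c1ccccc1
Why: Under equilibrating silylation the more substituted C1=C2 enol ether should predominate, and α-selenenylation of a silyl enol ether places selenium on C2.

Step 11
Reactants: 18
Product: 20 (1S,6R)-3-{[tert-butyl(dimethyl)silyl]oxymethyl}-4-oxo-6-(propan-2-yl)cyclohex-2-en-1-yl (Z)-2-methylbut-2-enoate, via selenoxide 19 (not isolated)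
Conditions: 30% H2O2, pyridine, CH2Cl2, 0 °C to rt
Reagents that add atoms: none
Why: Selenoxide syn elimination avoids the β-hydrogens on the oxygen-bearing C7, so the double bond enters the ring at C2–C3 in conjugation with the ketone.

Step 12
Reactants: 20
Product: 22 (1R,5S,6S)-5-hydroxy-3-{[tert-butyl(dimethyl)silyl]oxymethyl}-4-oxo-6-(propan-2-yl)cyclohex-2-en-1-yl (Z)-2-methylbut-2-enoate (C6 hydroxyl trans to isopropyl), via lithium dienolate 21 (not isolated)
Conditions: LiN(SiMe3)2, THF, −78 °C; 2-(phenylsulfonyl)-3-phenyloxaziridine, −78 °C; AcOH quench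
Reagents that add atoms: 2-(phenylsulfonyl)-3-phenyloxaziridine, O=S(=O)(N1OC1c1ccccc1)c1ccccc1
Why: Kinetic deprotonation of the enone at C6 (α') gives the cross-conjugated dienolate, which the N-sulfonyloxaziridine hydroxylates on the face anti to the C5 isopropyl and C4 ester groups, so O6 is set trans to isopropyl (also the more stable epimer).

Step 13
Reactants: 8
Product: 23 (Z)-2-methylbut-2-en-1-ol
Conditions: LiAlH4, Et2O, 0 °C to rt
Reagents that add atoms: none
Why: Hydride reduction of the acid gives the allylic alcohol without touching the trisubstituted alkene or its Z geometry.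

Step 14
Reactants: 23
Product: 24 [(2S,3R)-2,3-dimethyloxiran-2-yl]methanol
Conditions: Ti(OiPr)4 (10 mol %), L-(+)-diethyl tartrate (12 mol %), tBuOOH, 4 Å molecular sieves, CH2Cl2, −20 °C
Reagents that add atoms: tert-butyl hydroperoxide, CC(C)(C)OO
Why: Sharpless asymmetric epoxidation: the L-(+)-tartrate titanium complex delivers oxygen to the enantioface that gives the (2S,3R) epoxy alcohol, and syn addition keeps the Z geometry as the cis relation of CH2OH and the C3 methyl.

Step 15
Reactants: 24
Product: 25 (2R,3R)-2,3-dimethyloxirane-2-carboxylic acid (epoxyangelic acid)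
Conditions: RuCl3·xH2O (2 mol %), NaIO4, MeCN/EtOAc/H2O, 0 °C to rt
Reagents that add atoms: water, O
Why: RuO4-catalysed oxidation takes the primary alcohol through the aldehyde hydrate to the acid and leaves the epoxide and both stereocentres untouched (the C2 descriptor becomes R only through the change in CIP priority).

Step 16
Reactants: 22; 25
Product: 27 TBS ether of the target (22 acylated on O6 by 25), via mixed anhydride 26 (not isolated)
Conditions: 25, 2,4,6-trichlorobenzoyl chloride, Et3N, THF, rt; then 22, DMAP (0.2 equiv), toluene, rt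
Reagents that add atoms: none
Why: Yamaguchi esterification couples the α-hydroxy ketone with the hindered glycidic acid through its mixed anhydride; C6 stays in the more stable trans configuration and the enantiopure acid fixes both epoxide centres.

Step 17
Reactants: 27
Product: 28 (4R,5R,6S)-2-(hydroxymethyl)-4-[(Z)-2-methylbut-2-enoyloxy]-6-[(2R,3R)-2,3-dimethyloxirane-2-carbonyloxy]-5-(propan-2-yl)cyclohex-2-en-1-one (CNP0293054.1)
Conditions: HF·pyridine, pyridine, THF, 0 °C
Reagents that add atoms: none
Why: Buffered fluoride cleavage of the primary allylic silyl ether should leave the glycidic ester, the angelate and the enone intact.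

**Compound list**
1 | furan | c1ccoc1 | starting material
2 | 3-acryloyl-1,3-oxazolidin-2-one | C=CC(=O)N1CCOC1=O | starting material
3 | 3-[(1R,2R,4R)-7-oxabicyclo[2.2.1]hept-5-ene-2-carbonyl]-1,3-oxazolidin-2-one (endo) | O=C(N1CCOC1=O)[C@@H]2C[C@@H]3C=C[C@H]2O3 | intermediate
4 | [(1R,2S,4R)-7-oxabicyclo[2.2.1]hept-5-en-2-yl]methanol | OC[C@@H]1C[C@@H]2C=C[C@H]1O2 | intermediate
5 | tert-butyl(dimethyl){[(1R,2S,4R)-7-oxabicyclo[2.2.1]hept-5-en-2-yl]methoxy}silane | CC(C)(C)[Si](C)(C)OC[C@@H]1C[C@@H]2C=C[C@H]1O2 | intermediate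
6 | isopropyllithium | [Li]C(C)C | starting material
7 | (1R,2S,5R)-5-{[tert-butyl(dimethyl)silyl]oxymethyl}-2-(propan-2-yl)cyclohex-3-en-1-ol | O[C@@H]1C[C@@H](CO[Si](C)(C)C(C)(C)C)C=C[C@@H]1C(C)C | intermediate
8 | angelic acid, (Z)-2-methylbut-2-enoic acid | C/C=C(/C)C(=O)O | starting material
9 | angelic 2,4,6-trichlorobenzoic anhydride (formed in the flask) | C/C=C(/C)C(=O)OC(=O)c1c(Cl)cc(Cl)cc1Cl | intermediate
10 | (1R,2S,5R)-5-{[tert-butyl(dimethyl)silyl]oxymethyl}-2-(propan-2-yl)cyclohex-3-en-1-yl (Z)-2-methylbut-2-enoate | C/C=C(/C)C(=O)O[C@@H]1C[C@@H](CO[Si](C)(C)C(C)(C)C)C=C[C@@H]1C(C)C | intermediate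
11 | (1R,2S,5R)-5-(hydroxymethyl)-2-(propan-2-yl)cyclohex-3-en-1-yl (Z)-2-methylbut-2-enoate | C/C=C(/C)C(=O)O[C@@H]1C[C@@H](CO)C=C[C@@H]1C(C)C | intermediate
12 | O7-dimethylsilyl (Si–H) ether of 11 (formed in the flask) | C/C=C(/C)C(=O)O[C@@H]1C[C@@H](CO[SiH](C)C)C=C[C@@H]1C(C)C | intermediate
13 | cis-fused oxasilolane, silicon bonded to C1 and O7 (formed in the flask) | C/C=C(/C)C(=O)O[C@@H]1C[C@H]2CO[Si](C)(C)[C@H]2C[C@@H]1C(C)C | intermediate
14 | (1R,2R,4S,5S)-4-hydroxy-5-(hydroxymethyl)-2-(propan-2-yl)cyclohexyl (Z)-2-methylbut-2-enoate | C/C=C(/C)C(=O)O[C@@H]1C[C@@H](CO)[C@@H](O)C[C@@H]1C(C)C | intermediate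
15 | (1R,2R,4S,5S)-5-{[tert-butyl(dimethyl)silyl]oxymethyl}-4-hydroxy-2-(propan-2-yl)cyclohexyl (Z)-2-methylbut-2-enoate | C/C=C(/C)C(=O)O[C@@H]1C[C@@H](CO[Si](C)(C)C(C)(C)C)[C@@H](O)C[C@@H]1C(C)C | intermediate
16 | (1R,2R,5S)-5-{[tert-butyl(dimethyl)silyl]oxymethyl}-4-oxo-2-(propan-2-yl)cyclohexyl (Z)-2-methylbut-2-enoate | C/C=C(/C)C(=O)O[C@@H]1C[C@@H](CO[Si](C)(C)C(C)(C)C)C(=O)C[C@@H]1C(C)C | intermediate
17 | C1=C2 trimethylsilyl enol ether of 16 (formed in the flask) | C/C=C(/C)C(=O)O[C@@H]1CC(CO[Si](C)(C)C(C)(C)C)=C(O[Si](C)(C)C)C[C@@H]1C(C)C | intermediate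
18 | C2-phenylselanyl derivative of ketone 16 (selenium anti to O4) | C/C=C(/C)C(=O)O[C@@H]1C[C@@](CO[Si](C)(C)C(C)(C)C)([Se]c2ccccc2)C(=O)C[C@@H]1C(C)C | intermediate
19 | selenoxide of 18 (formed in the flask) | C/C=C(/C)C(=O)O[C@@H]1C[C@@](CO[Si](C)(C)C(C)(C)C)([Se](=O)c2ccccc2)C(=O)C[C@@H]1C(C)C | intermediate
20 | (1S,6R)-3-{[tert-butyl(dimethyl)silyl]oxymethyl}-4-oxo-6-(propan-2-yl)cyclohex-2-en-1-yl (Z)-2-methylbut-2-enoate | C/C=C(/C)C(=O)O[C@@H]1C=C(CO[Si](C)(C)C(C)(C)C)C(=O)C[C@@H]1C(C)C | intermediate
21 | lithium C1=C6 dienolate of 20 (formed in the flask) | [Li+].C/C=C(/C)C(=O)O[C@@H]1C=C(CO[Si](C)(C)C(C)(C)C)C([O-])=C[C@@H]1C(C)C | intermediate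
22 | (1R,5S,6S)-5-hydroxy-3-{[tert-butyl(dimethyl)silyl]oxymethyl}-4-oxo-6-(propan-2-yl)cyclohex-2-en-1-yl (Z)-2-methylbut-2-enoate | C/C=C(/C)C(=O)O[C@@H]1C=C(CO[Si](C)(C)C(C)(C)C)C(=O)[C@@H](O)[C@@H]1C(C)C | intermediate
23 | (Z)-2-methylbut-2-en-1-ol | C/C=C(/C)CO | intermediate
24 | [(2S,3R)-2,3-dimethyloxiran-2-yl]methanol | OC[C@]1(C)O[C@@H]1C | intermediate
25 | (2R,3R)-2,3-dimethyloxirane-2-carboxylic acid | OC(=O)[C@]1(C)O[C@@H]1C | intermediate
26 | (2R,3R)-2,3-dimethyloxirane-2-carboxylic 2,4,6-trichlorobenzoic anhydride (formed in the flask) | Clc1cc(Cl)c(C(=O)OC(=O)[C@]2(C)O[C@@H]2C)c(Cl)c1 | intermediate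
27 | C7 TBS ether of the target | C/C=C(/C)C(=O)O[C@@H]1C=C(CO[Si](C)(C)C(C)(C)C)C(=O)[C@@H](OC(=O)[C@]2(C)O[C@@H]2C)[C@@H]1C(C)C | intermediate
28 | (4R,5R,6S)-2-(hydroxymethyl)-4-[(Z)-2-methylbut-2-enoyloxy]-6-[(2R,3R)-2,3-dimethyloxirane-2-carbonyloxy]-5-(propan-2-yl)cyclohex-2-en-1-one | C/C=C(/C)C(=O)O[C@@H]1C=C(CO)C(=O)[C@@H](OC(=O)[C@]2(C)O[C@@H]2C)[C@@H]1C(C)C | target

**Step count**
Total steps: 17. Longest linear sequence: 14 steps (steps 1 to 12, 16 and 17).

**Steps most likely to fail**

Step 4. The organolithium may add at C6 as well as at C5, cleaving C4–O instead of C1–O, or it may act as a base toward the substrate. The fallback sets out from 5 and replaces the stoichiometric anionic SN2' reaction by a catalytic carbometallation: Pd(MeCN)2Cl2 (5 mol %), Fe(C5H4PPh2)2 and iPr2Zn in CH2Cl2 at rt. An isopropylpalladium species adds across the exo face of C5=C6 and β-oxygen elimination opens the bridge, which again should give the cis alcohol and rejoins the route at 7. This fallback makes no new compound (F0).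

Step 10. Enolisation may go toward C6 instead of C2, which would lead to the C5=C6 enone and loss of the C5 centre, or the C7 silyloxy group may be lost by β-elimination. The fallback sets out from 16 and oxygenates C6 first. Kinetic deprotonation at the C6 methylene (LiN(iPr)2, THF, −78 °C) and oxidation with the same oxaziridine give the 6-hydroxy ketone F1, and Et3SiCl with imidazole gives the triethylsilyl ether F2. A second kinetic deprotonation then takes place at C2, away from the silyloxy-bearing carbon, and PhSeBr gives the selenide F3. H2O2 with pyridine gives the enone silyl ether F4. Pyridinium p-toluenesulfonate in MeOH at 0 °C removes the secondary triethylsilyl group in the presence of the primary TBS ether and rejoins the route at 22, so steps 11 and 12 are not needed.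

Step 7. The hydrosilylation may be slow or misdirected: alkene migration by platinum hydride, delivery of silicon to C6, or reduction of the angelate. The fallback sets out from 11 and uses an electrophile-induced cyclisation. Boc2O with DMAP gives the tert-butyl carbonate F5. IBr in toluene at −80 °C closes a six-membered cyclic carbonate onto C1 with iodine trans on C6, the iodocarbonate F6. Bu3SnH with AIBN removes the iodine to give the cyclic carbonate F7, and K2CO3 in MeOH at 0 °C cleaves the carbonate and rejoins the route at 14.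

Further compounds
F0 | step 4 | none | none
F1 | step 10 | 6-hydroxy derivative of ketone 16 (hydroxyl trans to isopropyl) | C/C=C(/C)C(=O)O[C@@H]1C[C@@H](CO[Si](C)(C)C(C)(C)C)C(=O)[C@@H](O)[C@@H]1C(C)C
F2 | step 10 | O6 triethylsilyl ether of F1 | C/C=C(/C)C(=O)O[C@@H]1C[C@@H](CO[Si](C)(C)C(C)(C)C)C(=O)[C@@H](O[Si](CC)(CC)CC)[C@@H]1C(C)C
F3 | step 10 | C2-phenylselanyl derivative of F2 | C/C=C(/C)C(=O)O[C@@H]1C[C@@](CO[Si](C)(C)C(C)(C)C)([Se]c2ccccc2)C(=O)[C@@H](O[Si](CC)(CC)CC)[C@@H]1C(C)C
F4 | step 10 | O6 triethylsilyl ether of hydroxy enone 22 | C/C=C(/C)C(=O)O[C@@H]1C=C(CO[Si](C)(C)C(C)(C)C)C(=O)[C@@H](O[Si](CC)(CC)CC)[C@@H]1C(C)C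
F5 | step 7 | O7 tert-butyl carbonate of 11 | C/C=C(/C)C(=O)O[C@@H]1C[C@@H](COC(=O)OC(C)(C)C)C=C[C@@H]1C(C)C
F6 | step 7 | cyclic carbonate across O7 and C1 with iodine on C6 (trans to the C1 oxygen) | C/C=C(/C)C(=O)O[C@@H]1C[C@H]2COC(=O)O[C@H]2[C@H](I)[C@@H]1C(C)C
F7 | step 7 | cyclic carbonate across O7 and C1 (iodine removed) | C/C=C(/C)C(=O)O[C@@H]1C[C@H]2COC(=O)O[C@H]2C[C@@H]1C(C)C
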